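**Plan**

- Numbering used throughout: ring A (seven-membered) = C2 (alkene carbon bearing CH3), C3 (alkene CH), C4 (C=O), C5 (quaternary, CH3), C9 (ring-fusion CH), C10 (ester CH), C11 (CH2); ring B (five-membered) = C5, C6, C7, C8 (C(OH)i-Pr), C9; β is the face of the CH3 on C5.
- Feature: C10 is a homoallylic carbinol, joined through the single CH2 C11 to C2, so ring A opens at C10–C11 to an aldehyde and a 2-methylallyl ketone; ring B plus C10 are the six ring carbons of terpinen-4-ol, whose CH3 sits on C5 and whose C(OH)(i-Pr) is C8.
- Retrosynthetic cuts, in order: the C10–O acyl bond; C10–C11 (ring A, carbonyl–ene); C3–C4 (2-methylallyl addition to a C4 aldehyde); C5–C4 (vinyl conjugate addition); C5=C9 (aldol), which unfolds ring B to the ozonolysis product of the terpinen-4-ol ring.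
- Forward: ring B first (ozonolysis/aldol ring contraction), then quaternary C5, the 3-methylbut-3-enoyl chain, ring A by the ene closure, alkene conjugation, acylation, desilylation.
- Stereochemistry: C8 from (S)-terpinen-4-ol 1; C5 by addition anti to the pseudo-axial silyloxy group; C9 by equilibration of the aldehyde; C10 in the ene transition state held by the trans-disubstituted ring B.

Key step: step 9

Assumption: (S)-terpinen-4-ol of high enantiomeric purity is at hand; material of lower purity would be upgraded before step 1 by crystallisation of an ester derivative.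

**Route**

Step 1
Reactants: 1 (S)-terpinen-4-ol
Product: 2 (S)-tert-butyldimethylsilyl ether of terpinen-4-ol
Conditions: TBSOTf, 2,6-lutidine, CH2Cl2, 0 °C to rt
Reagents that add atoms: tert-butyldimethylsilyl trifluoromethanesulfonate (TBSOTf), CC(C)(C)[Si](C)(C)OS(=O)(=O)C(F)(F)F
Why: Silyl triflate with a hindered pyridine base is the standard silylation of hindered tertiary alcohols, and the chiral-pool centre (later C8) is not touched.

Step 2
Reactants: 2 (S)-tert-butyldimethylsilyl ether of terpinen-4-ol
Product: 3 (S)-3-(tert-butyldimethylsilyloxy)-3-isopropyl-6-oxoheptanal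
Conditions: O3, CH2Cl2, −78 °C; then PPh3, −78 °C to rt
Reagents that add atoms: ozone, [O-][O+]=O
Why: Ozonolysis with reductive work-up cleaves the only alkene into a methyl ketone and an aldehyde, while the silyl ether and C8 are inert.

Step 3
Reactants: 3 (S)-3-(tert-butyldimethylsilyloxy)-3-isopropyl-6-oxoheptanal
Product: 4 (R)-5-(tert-butyldimethylsilyloxy)-5-isopropyl-2-methylcyclopent-1-ene-1-carbaldehyde
Conditions: piperidine (cat.), AcOH (cat.), toluene, 40 °C, 4 Å molecular sieves
Reagents that add atoms: none
Why: Amine-mediated intramolecular aldol condensation (the enamine of the aldehyde adds 5-exo to the methyl ketone, then the new tertiary hydroxyl leaves as water) closes ring B as the tetrasubstituted enal, as is usual for keto aldehydes from 1-methylcyclohexene ozonolysis; the weakly basic silyl ether oxygen should stay in place under the buffered, mild conditions.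

Step 4
Reactants: 4 (R)-5-(tert-butyldimethylsilyloxy)-5-isopropyl-2-methylcyclopent-1-ene-1-carbaldehyde; 5 vinylmagnesium bromide
Product: 7 5β-(tert-butyldimethylsilyloxy)-5α-isopropyl-2β-methyl-2α-vinylcyclopentane-1β-carbaldehyde (CH3 on C5, OSi on C8 and CHO on C9 all on the β face), via trimethylsilyl enol ether 6 (not isolated)
Conditions: 5, CuBr·SMe2 (10 mol %), TMSCl, HMPA, THF, −78 °C; then K2CO3 (cat.), MeOH, 0 °C to rt
Reagents that add atoms: vinylmagnesium bromide 5, C=C[Mg]Br
Why: Copper-catalysed, TMSCl-accelerated conjugate addition of a vinyl Grignard reagent to a β,β-disubstituted enal creates the quaternary C5: in the favoured envelope of the cyclopentene the larger isopropyl group lies pseudo-equatorial and the silyloxy group pseudo-axial over one face, so vinyl should enter anti to the silyloxy group, and methanolysis of the silyl enol ether under mild base lets the formyl group at C9 settle on the face away from the isopropyl and vinyl groups.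

Step 5
Reactants: 7 5β-(tert-butyldimethylsilyloxy)-5α-isopropyl-2β-methyl-2α-vinylcyclopentane-1β-carbaldehyde
Product: 8 [5β-(tert-butyldimethylsilyloxy)-5α-isopropyl-2β-methyl-2α-vinylcyclopent-1β-yl]methanol
Conditions: NaBH4, MeOH, 0 °C
Reagents that add atoms: none
Why: Borohydride reduction masks C10 as a primary alcohol so that the vinyl group can be cleaved to a second aldehyde without two formyl groups competing, and it fixes C9 against epimerisation.

Step 6
Reactants: 8 [5β-(tert-butyldimethylsilyloxy)-5α-isopropyl-2β-methyl-2α-vinylcyclopent-1β-yl]methanol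
Product: 9 3β-(tert-butyldimethylsilyloxy)-2β-(hydroxymethyl)-3α-isopropyl-1β-methylcyclopentane-1α-carbaldehyde
Conditions: O3, CH2Cl2/MeOH, −78 °C; then PPh3, −78 °C to rt
Reagents that add atoms: ozone, [O-][O+]=O
Why: Ozonolysis of the terminal vinyl group with reductive work-up gives the C4 aldehyde on the quaternary carbon; the free primary hydroxyl is tolerated and the trans placement of C4 and C10 on ring B disfavours lactol formation.

Step 7
Reactants: 9 3β-(tert-butyldimethylsilyloxy)-2β-(hydroxymethyl)-3α-isopropyl-1β-methylcyclopentane-1α-carbaldehyde; 10 3-chloro-2-methylprop-1-ene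
Product: 11 1-[3β-(tert-butyldimethylsilyloxy)-2β-(hydroxymethyl)-3α-isopropyl-1β-methylcyclopent-1α-yl]-3-methylbut-3-en-1-ol (both C4 epimers, used together)
Conditions: 10, Mg, THF (Grignard reagent formed first, 3 equiv); then 9, THF, 0 °C; aq. NH4Cl
Reagents that add atoms: 3-chloro-2-methylprop-1-ene 10 (as its Grignard reagent), CC(=C)CCl
Why: Grignard addition of the 2-methylallyl reagent to the aldehyde (one equivalent is consumed by the free hydroxyl) brings in C3, C2 with its methyl group and C11; allylic Grignard reagents add readily to hindered aldehydes, and the new carbinol configuration is irrelevant because it is oxidised in the next step.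

Step 8
Reactants: 11 1-[3β-(tert-butyldimethylsilyloxy)-2β-(hydroxymethyl)-3α-isopropyl-1β-methylcyclopent-1α-yl]-3-methylbut-3-en-1-ol
Product: 12 5β-(tert-butyldimethylsilyloxy)-5α-isopropyl-2β-methyl-2α-(3-methylbut-3-enoyl)cyclopentane-1β-carbaldehyde
Conditions: Dess–Martin periodinane (3 equiv), pyridine, CH2Cl2, 0 °C to rt
Reagents that add atoms: none
Why: Dess–Martin oxidation turns the secondary homoallylic alcohol into the β,γ-unsaturated ketone and the primary alcohol into the aldehyde in one operation under buffered, non-enolising conditions, so the alkene stays out of conjugation and C9 keeps its configuration.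

Step 9
Reactants: 12 5β-(tert-butyldimethylsilyloxy)-5α-isopropyl-2β-methyl-2α-(3-methylbut-3-enoyl)cyclopentane-1β-carbaldehyde
Product: 13 trans-fused hydroazulenone with exocyclic methylene on C2, ketone at C4, 5β-CH3, 8β-OSi(t-Bu)Me2, 8α-i-Pr, 9α-H and free 10α-OH (hydroxyl cis to H9)
Conditions: Me2AlCl (2 equiv), CH2Cl2, −78 to −40 °C; aq. potassium sodium tartrate work-up
Reagents that add atoms: none
Why: Me2AlCl binds the formyl oxygen and C11, the terminal CH2 of the 1,1-disubstituted alkene, attacks C10 in an asynchronous ene process in which C–C bond formation runs ahead (positive charge builds at the tertiary C2) and a hydrogen of the allylic methyl group then passes to oxygen, after which the Al–CH3 bond takes up the hydroxyl proton as methane so that no protic acid is set free. The closest known reaction type is the Me2AlCl-promoted intramolecular carbonyl–ene cyclisation of aldehydes tethered next to the central alkene carbon (type 2), which gives 3-methylenecyclohexanols and 3-methylenecycloheptanols. Ring A closes in a seven-membered mode that is endo with respect to the alkene (C2 and C11 both become ring atoms) and exo with respect to the carbonyl group. The new stereocentre C10 is controlled by the trans-1,2-disubstituted ring B: the forming C10–C11 bond lies anti to the C9–C8 bond, and the aluminium-bound oxygen takes the outer position between H9 and C8 and not the crowded one between the quaternary carbons C5 and C8, which places the hydroxyl cis to H9 (10α). The step needs aldehyde-over-ketone chemoselectivity, bonding through the alkene terminus and not through an enol at C3, and an alkene that has not slipped into conjugation; these are secured by the greater Lewis basicity and lower hindrance of the formyl group, by the 1,1-disubstitution that directs attack to the CH2 terminus, and by the proton-scavenging Al–CH3 bond at low temperature. Which allylic hydrogen is finally lost does not matter, since every alkene isomer is taken to the same enone in step 10.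

Step 10
Reactants: 13 hydroazulenone with exocyclic methylene and free 10α-OH
Product: 14 conjugated hydroazulenone (C2=C3 enone, CH3 on C2) with 8β-OSi(t-Bu)Me2 and free 10α-OH
Conditions: DBU (0.5 equiv), CH2Cl2, rt
Reagents that add atoms: none
Why: Base-mediated prototropic isomerisation of a β,γ-unsaturated ketone through its dienolate moves the exocyclic alkene into the ring in conjugation with the C4 ketone (the trisubstituted enone is the expected thermodynamic isomer), and no stereocentre is acidic under these conditions.

Step 11
Reactants: 15 4-hydroxybenzoic acid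
Product: 17 4-(tert-butyldimethylsilyloxy)benzoic acid, via bis-silyl ester 16 (not isolated)
Conditions: TBSCl (2.2 equiv), imidazole, DMF, rt; then AcOH/THF/H2O, rt
Reagents that add atoms: tert-butyldimethylsilyl chloride (TBSCl), CC(C)(C)[Si](C)(C)Cl
Why: Exhaustive silylation followed by selective hydrolysis of the labile silyl ester leaves the phenol as an aryl silyl ether and frees the carboxylic acid.

Step 12
Reactants: 14 conjugated hydroazulenone with free 10α-OH; 17 4-(tert-butyldimethylsilyloxy)benzoic acid
Product: 18 10α-[4-(tert-butyldimethylsilyloxy)benzoyloxy] enone with 8β-OSi(t-Bu)Me2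
Conditions: EDC·HCl, DMAP, CH2Cl2, 0 °C to rt
Reagents that add atoms: 4-(tert-butyldimethylsilyloxy)benzoic acid 17, CC(C)(C)[Si](C)(C)Oc1ccc(cc1)C(O)=O
Why: Steglich esterification (carbodiimide activation with DMAP as acyl-transfer catalyst) acylates the secondary C10 hydroxyl with retention, and the silylated tertiary oxygen cannot compete.

Step 13
Reactants: 18 10α-[4-(tert-butyldimethylsilyloxy)benzoyloxy] enone with 8β-OSi(t-Bu)Me2
Product: 19 CNP0210039.1, (5S,8R,9S,10S) in the numbering used here
Conditions: aq. HF (48 %), MeCN, 0 °C to rt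
Reagents that add atoms: none
Why: HF cleaves both Si–O bonds (the aryl silyl ether quickly, the hindered tertiary silyl ether more slowly) under acidic, non-basic conditions that spare the aryl ester and avoid vinylogous elimination of the C10 acyloxy group from the enone.

**Compound list**

1 | (S)-terpinen-4-ol | CC1=CC[C@](O)(C(C)C)CC1 | starting material
2 | (S)-tert-butyldimethylsilyl ether of terpinen-4-ol | CC1=CC[C@](O[Si](C)(C)C(C)(C)C)(C(C)C)CC1 | intermediate
3 | (S)-3-(tert-butyldimethylsilyloxy)-3-isopropyl-6-oxoheptanal | O=CC[C@](O[Si](C)(C)C(C)(C)C)(C(C)C)CCC(C)=O | intermediate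
4 | (R)-5-(tert-butyldimethylsilyloxy)-5-isopropyl-2-methylcyclopent-1-ene-1-carbaldehyde | O=CC1=C(C)CC[C@@]1(O[Si](C)(C)C(C)(C)C)C(C)C | intermediate
5 | vinylmagnesium bromide | C=C[Mg]Br | starting material
6 | trimethylsilyl enol ether of 7 (CH3 and OSi(t-Bu)Me2 cis, vinyl and i-Pr cis; enol ether geometry not defined) | C=C[C@@]1(C)CC[C@@](O[Si](C)(C)C(C)(C)C)(C(C)C)C1=CO[Si](C)(C)C | intermediate (not isolated)
7 | 5β-(tert-butyldimethylsilyloxy)-5α-isopropyl-2β-methyl-2α-vinylcyclopentane-1β-carbaldehyde | C=C[C@@]1(C)CC[C@@](O[Si](C)(C)C(C)(C)C)(C(C)C)[C@@H]1C=O | intermediate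
8 | [5β-(tert-butyldimethylsilyloxy)-5α-isopropyl-2β-methyl-2α-vinylcyclopent-1β-yl]methanol | C=C[C@@]1(C)CC[C@@](O[Si](C)(C)C(C)(C)C)(C(C)C)[C@@H]1CO | intermediate
9 | 3β-(tert-butyldimethylsilyloxy)-2β-(hydroxymethyl)-3α-isopropyl-1β-methylcyclopentane-1α-carbaldehyde | O=C[C@@]1(C)CC[C@@](O[Si](C)(C)C(C)(C)C)(C(C)C)[C@@H]1CO | intermediate
10 | 3-chloro-2-methylprop-1-ene | CC(=C)CCl | starting material
11 | 1-[3β-(tert-butyldimethylsilyloxy)-2β-(hydroxymethyl)-3α-isopropyl-1β-methylcyclopent-1α-yl]-3-methylbut-3-en-1-ol (carbinol C4 unassigned) | C=C(C)CC(O)[C@@]1(C)CC[C@@](O[Si](C)(C)C(C)(C)C)(C(C)C)[C@@H]1CO | intermediate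
12 | 5β-(tert-butyldimethylsilyloxy)-5α-isopropyl-2β-methyl-2α-(3-methylbut-3-enoyl)cyclopentane-1β-carbaldehyde | C=C(C)CC(=O)[C@@]1(C)CC[C@@](O[Si](C)(C)C(C)(C)C)(C(C)C)[C@@H]1C=O | intermediate
13 | trans-fused hydroazulenone: C2 exocyclic methylene, C4 ketone, 5β-CH3, 8β-OSi(t-Bu)Me2, 8α-i-Pr, 9α-H, 10α-OH | C=C1CC(=O)[C@@]2(C)CC[C@@](O[Si](C)(C)C(C)(C)C)(C(C)C)[C@@H]2[C@@H](O)C1 | intermediate
14 | conjugated enone (C2=C3, CH3 on C2) with 5β-CH3, 8β-OSi(t-Bu)Me2, 8α-i-Pr, 9α-H, 10α-OH | CC1=CC(=O)[C@@]2(C)CC[C@@](O[Si](C)(C)C(C)(C)C)(C(C)C)[C@@H]2[C@@H](O)C1 | intermediate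
15 | 4-hydroxybenzoic acid | OC(=O)c1ccc(O)cc1 | starting material
16 | tert-butyldimethylsilyl 4-(tert-butyldimethylsilyloxy)benzoate | CC(C)(C)[Si](C)(C)Oc1ccc(cc1)C(=O)O[Si](C)(C)C(C)(C)C | intermediate (not isolated)
17 | 4-(tert-butyldimethylsilyloxy)benzoic acid | CC(C)(C)[Si](C)(C)Oc1ccc(cc1)C(O)=O | intermediate
18 | 10α-[4-(tert-butyldimethylsilyloxy)benzoyloxy] enone with 8β-OSi(t-Bu)Me2 | CC1=CC(=O)[C@@]2(C)CC[C@@](O[Si](C)(C)C(C)(C)C)(C(C)C)[C@@H]2[C@@H](OC(=O)c2ccc(O[Si](C)(C)C(C)(C)C)cc2)C1 | intermediate
19 | CNP0210039.1: 10α-(4-hydroxybenzoyloxy) enone with 8β-OH, 8α-i-Pr, 5β-CH3, 9α-H | CC1=CC(=O)[C@@]2(C)CC[C@@](O)(C(C)C)[C@@H]2[C@@H](OC(=O)c2ccc(O)cc2)C1 | target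

**Step count and weak points**

Total steps: 13 (12 in the main line and 1 for acid 17). Longest linear sequence: 12 steps (steps 1–10, 12, 13) from (S)-terpinen-4-ol.

Step 4. What may go wrong: poor or reversed facial selectivity of the vinyl transfer to C5, because the two groups on C8 differ little in a flexible five-membered ring; incomplete equilibration at C9, or loss of the silyloxy group from the aldehyde enolate, would add to it. The fallback sets out from silyl ether 2 and returns at alcohol 8. Allylic oxidation of 2 (CrO3, 3,5-dimethylpyrazole, CH2Cl2, −20 °C) at the CH2 next to the alkene CH should give (R)-6-(tert-butyldimethylsilyloxy)-6-isopropyl-3-methylcyclohex-2-en-1-one F1. Copper-catalysed addition of vinylmagnesium bromide 5 (CuBr·SMe2, THF, −40 °C) then builds the quaternary carbon on a six-membered ring whose half-chair is biased (isopropyl equatorial, silyloxy axial next to the carbonyl group). Axial, anti-parallel attack puts vinyl trans to the silyloxy group and should give 6-(tert-butyldimethylsilyloxy)-6-isopropyl-3-methyl-3-vinylcyclohexan-1-one F2. Formylation at the only enolisable position (NaH, HCO2Et, THF) gives the 2-(hydroxymethylene) ketone F3, and Regitz deformylative diazo transfer (4-acetamidobenzenesulfonyl azide, Et3N, MeCN) gives the 2-diazo ketone F4. Photochemical Wolff rearrangement in methanol (hν, MeOH; then NaOMe, MeOH, 0 °C to equilibrate C9) contracts the ring, the former carbonyl carbon becoming C10, and gives methyl 5β-(tert-butyldimethylsilyloxy)-5α-isopropyl-2β-methyl-2α-vinylcyclopentane-1β-carboxylate F5. LiAlH4 (THF, 0 °C) reduces F5 to alcohol 8. This detour also replaces the ozonolysis and aldol ring contraction of steps 2 and 3.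

Step 9. What may go wrong: closure through the alternative geometry in which the aluminium-bound oxygen sits syn to the methyl hydrogens (fully concerted hydrogen transfer), which would put the hydroxyl on the β face; migration of the alkene into conjugation before cyclisation would stop the reaction altogether. The fallback sets out from keto aldehyde 12 and returns at ester 18. If the cyclisation delivers mainly the 10β-hydroxy epimer of the methylene ketone F6, treatment with DBU as in step 10 gives the 10β-hydroxy epimer of the conjugated enone F7. A Mitsunobu reaction with acid 17 (PPh3, diisopropyl azodicarboxylate, toluene, 0 °C) then forms the ester with inversion at C10 and gives 18 directly, so C10 is set by displacement and not in the ring closure.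

Step 13. What may go wrong: slow cleavage of the hindered tertiary silyl ether, during which acid-promoted loss of the tertiary hydroxyl or cleavage and elimination of the C10 ester can compete. The fallback sets out from hydroxy enone 14 and returns at target 19. The tertiary silyl ether is removed first, while no ester is present (aq. HF, MeCN, 40 °C), to give the 8β,10α-diol of the enone F8. Steglich esterification with 17 (EDC·HCl, DMAP, CH2Cl2) acylates only the secondary hydroxyl and gives the 10α-[4-(tert-butyldimethylsilyloxy)benzoate] with free tertiary hydroxyl F9. Brief treatment with HF·pyridine (THF, 0 °C) cleaves the aryl silyl ether and gives 19.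

**Further compounds**

F1 | step 4 | (R)-6-(tert-butyldimethylsilyloxy)-6-isopropyl-3-methylcyclohex-2-en-1-one | CC1=CC(=O)[C@](O[Si](C)(C)C(C)(C)C)(C(C)C)CC1
F2 | step 4 | 6-(tert-butyldimethylsilyloxy)-6-isopropyl-3-methyl-3-vinylcyclohexan-1-one (vinyl trans to silyloxy) | C=C[C@@]1(C)CC[C@@](O[Si](C)(C)C(C)(C)C)(C(C)C)C(=O)C1
F3 | step 4 | 2-(hydroxymethylene) derivative of F2 | C=C[C@@]1(C)CC[C@@](O[Si](C)(C)C(C)(C)C)(C(C)C)C(=O)C1=CO
F4 | step 4 | 2-diazo derivative of F2 | C=C[C@@]1(C)CC[C@@](O[Si](C)(C)C(C)(C)C)(C(C)C)C(=O)C1=[N+]=[N-]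
F5 | step 4 | methyl 5β-(tert-butyldimethylsilyloxy)-5α-isopropyl-2β-methyl-2α-vinylcyclopentane-1β-carboxylate | C=C[C@@]1(C)CC[C@@](O[Si](C)(C)C(C)(C)C)(C(C)C)[C@@H]1C(=O)OC
F6 | step 9 | 10β-hydroxy epimer of methylene ketone 13 | C=C1CC(=O)[C@@]2(C)CC[C@@](O[Si](C)(C)C(C)(C)C)(C(C)C)[C@@H]2[C@H](O)C1
F7 | step 9 | 10β-hydroxy epimer of enone 14 | CC1=CC(=O)[C@@]2(C)CC[C@@](O[Si](C)(C)C(C)(C)C)(C(C)C)[C@@H]2[C@H](O)C1
F8 | step 13 | 8β,10α-diol of the enone (desilylated 14) | CC1=CC(=O)[C@@]2(C)CC[C@@](O)(C(C)C)[C@@H]2[C@@H](O)C1
F9 | step 13 | 10α-[4-(tert-butyldimethylsilyloxy)benzoate] of F8 with free tertiary hydroxyl | CC1=CC(=O)[C@@]2(C)CC[C@@](O)(C(C)C)[C@@H]2[C@@H](OC(=O)c2ccc(O[Si](C)(C)C(C)(C)C)cc2)C1
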